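## Retrosynthetic overview

Numbering: C1 = angelate carbinol, C2 = 2-methylbutanoate carbinol, C3 = CH2, C4 = methyl-bearing quaternary C, C5 = CH next to ketone C6, C7=C8(CH3) = enone alkene, C9 = allylic CH, C10 = CH, C11 = CMe2; the cyclobutane is C4–C5–C10–C9.
Feature used: the cyclobutane and the bridge C3–C2–C1–C11 form a bicyclo[4.1.1]octane with bridgeheads C4 and C10 and a hidden mirror plane through them. It is a bicyclo[1.1.0]butane whose central C4–C10 bond has taken up a four-carbon chain that ends in CMe2.
Late disconnections: C1/C2 esters ⇒ trans-diol; enone bond C7–C8 ⇒ C5-acetyl enol ether + C9-ethynyl; C5–C6 and C9–C8 ⇒ two amide-directed C–H functionalisations on the cyclobutane face opposite the bridge; C4–CH3 ⇒ the directing carboxamide; C1/C2 oxygens ⇒ C1 ketone.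
Key disconnection: C10–C11 and C3–C4 ⇒ methyl bicyclo[1.1.0]butane-1-carboxylate + 3-silyloxy-4-methylpenta-1,3-diene (Lewis-acid formal (4+3)).
Ring order: cyclobutane (purchased) → bicyclobutane (step 3) → seven-membered ring (step 5) → six-membered enone ring (step 21).

Key step: step 5

Assumption: no model predicts how the chiral ligand of step 12 tells C5 from C9 in this new cage; the ligand is used as the enantiomer that functionalises C5, as judged from the first run.

## Route

Step 1
Reactants: 1 methyl 3-oxocyclobutane-1-carboxylate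
Product: 2 methyl cis-3-hydroxycyclobutane-1-carboxylate
Conditions: NaBH4, MeOH, 0 °C
Reagents that add atoms: none
Why: Borohydride reduction of a cyclobutanone, in which hydride should approach anti to the ester and give mainly the cis alcohol; the relationship is immaterial because the ester-bearing carbon is planarised in step 3.

Step 2
Reactants: 2 methyl cis-3-hydroxycyclobutane-1-carboxylate
Product: 3 methyl cis-3-(p-toluenesulfonyloxy)cyclobutane-1-carboxylate
Conditions: TsCl, Et3N, DMAP (cat.), CH2Cl2, 0 °C → rt
Reagents that add atoms: p-toluenesulfonyl chloride Cc1ccc(cc1)S(=O)(=O)Cl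
Why: O-sulfonylation with retention at carbon installs the leaving group without requiring an SN2 displacement at a cyclobutyl carbon.

Step 3
Reactants: 3 methyl cis-3-(p-toluenesulfonyloxy)cyclobutane-1-carboxylate
Product: 4 methyl bicyclo[1.1.0]butane-1-carboxylate
Conditions: NaN(SiMe3)2, THF, −78 → 0 °C; aqueous work-up, careful concentration, kept as a titrated CH2Cl2 solution
Reagents that add atoms: none
Why: Transannular 1,3-elimination (3-exo-tet enolate alkylation), the classical entry to bicyclobutane-1-carboxylates, in which the planar ester enolate displaces the sulfonate across the ring.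

Step 4
Reactants: 5 4-methylpent-1-en-3-one
Product: 6 3-(tert-butyldimethylsilyloxy)-4-methylpenta-1,3-diene
Conditions: TBSOTf, Et3N, CH2Cl2, 0 °C
Reagents that add atoms: tert-butyldimethylsilyl triflate CC(C)(C)[Si](C)(C)OS(=O)(=O)C(F)(F)F
Why: Soft enolisation (silyl triflate/amine); the ketone carries α-hydrogen only on its isopropyl side, so only the tetrasubstituted enol ether can form.

Step 5
Reactants: 4 methyl bicyclo[1.1.0]butane-1-carboxylate; 6 3-(tert-butyldimethylsilyloxy)-4-methylpenta-1,3-diene
Product: 8 methyl 5,5-dimethyl-4-oxobicyclo[4.1.1]octane-1-carboxylate, via TBS enol ether cycloadduct 7 (not isolated)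
Conditions: Al(OTf)3 (10 mol %), 4 Å MS, 6 (1.5 equiv), CH2Cl2, 0 °C → rt, slow addition of 4; then 1 M HCl, THF, rt
Reagents that add atoms: none
Why: This is the known Lewis-acid-catalysed formal (4+3) annulation of acyl bicyclobutanes with 2-silyloxydienes: binding of Al(OTf)3 to the ester carbonyl weakens the strained C4–C10 bond, and the electron-rich carbon C11 of 6 opens it by backside attack at C10, the bridgehead that bears only hydrogen (a homologous Mukaiyama–Michael addition), so the energy stored in the bicyclobutane offsets the congestion of the new secondary–quaternary bond. The C4 ester enolate and the O-silylated vinyl ketone (C1, C2=C3) then sit on the same cyclobutane, and C4 adds to C3 in a 7-endo-trig conjugate closure that forms the seven-membered ring and leaves silyl enol ether 7, which the acid work-up converges on ketone 8. No stereocentre is created, because 8 keeps a mirror plane through C4, C10 and the bridge, and the only geometric demand, a cis-1,3 span across the puckered four-membered ring, is enforced by the tether. The step needs only regiochemical control, which the substrates supply, since C11 is the single nucleophilic carbon of 6 and C10 the single acceptor-free bridgehead of 4. The competing 1,2-closure onto C1 (formal (3+2) to a bicyclo[2.1.1]hexane) would have to line up three contiguous fully substituted carbons and should lose to the 1,4-mode. Only the fully substituted nucleophilic terminus and the plain ester as activating group lie outside the documented scope.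

Step 6
Reactants: 8 methyl 5,5-dimethyl-4-oxobicyclo[4.1.1]octane-1-carboxylate
Product: 9 methyl 5,5-dimethyl-4-(triethylsilyloxy)bicyclo[4.1.1]oct-3-ene-1-carboxylate
Conditions: TESOTf, Et3N, CH2Cl2, 0 °C
Reagents that add atoms: triethylsilyl triflate CC[Si](CC)(CC)OS(=O)(=O)C(F)(F)F
Why: Soft enolisation of purified 8; C11 is quaternary and the ester has no α-hydrogen, so the enol ether can only form toward C2.

Step 7
Reactants: 9 methyl 5,5-dimethyl-4-(triethylsilyloxy)bicyclo[4.1.1]oct-3-ene-1-carboxylate
Product: 11 methyl (3S)-3-hydroxy-5,5-dimethyl-4-oxobicyclo[4.1.1]octane-1-carboxylate (local 2S), via silyloxy-oxirane 10 (not isolated)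
Conditions: L-fructose-derived Shi ketone (1,2:4,5-di-O-isopropylidene-β-L-erythro-2,3-hexodiulo-2,6-pyranose, 30 mol %), Oxone (2KHSO5·KHSO4·K2SO4), K2CO3, Bu4NHSO4, MeCN–CH2(OMe)2/aq. Na2B4O7–Na2EDTA buffer, 0 °C; then AcOH–THF–H2O, rt
Reagents that add atoms: potassium peroxymonosulfate (active part of Oxone) [K+].[O-]S(=O)(=O)OO
Why: Shi asymmetric epoxidation used as a Rubottom-type oxidation: in the spiro transition state the only vinylic hydrogen (on C2) occupies the blocked quadrant of the dioxirane while C3 and the bulky C11 point outward, so, by analogy with 1-aryl- and 1-acyloxycycloalkenes, the L-series ketone should deliver oxygen to the face that gives (2S), and oxirane 10 collapses to the hydroxy ketone.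

Step 8
Reactants: 11 methyl (3S)-3-hydroxy-5,5-dimethyl-4-oxobicyclo[4.1.1]octane-1-carboxylate
Product: 12 methyl (3S,4S)-3,4-dihydroxy-5,5-dimethylbicyclo[4.1.1]octane-1-carboxylate (trans-diol, local 1S,2S)
Conditions: Me4NBH(OAc)3, AcOH–MeCN, −20 °C → rt
Reagents that add atoms: none
Why: Saksena–Evans hydroxyl-directed reduction: boron exchanges an acetate for the C2 oxygen and passes hydride to C1 from that same face, so the new C1 hydroxyl ends up trans to C2–OH, and the ester is untouched.

Step 9
Reactants: 12 methyl (3S,4S)-3,4-dihydroxy-5,5-dimethylbicyclo[4.1.1]octane-1-carboxylate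
Product: 13 methyl (3S,4S)-3,4-(isopropylidenedioxy)-5,5-dimethylbicyclo[4.1.1]octane-1-carboxylate
Conditions: 2,2-dimethoxypropane, PPTS (cat.), CH2Cl2, rt
Reagents that add atoms: 2,2-dimethoxypropane COC(C)(C)OC
Why: Transketalisation; the flexible seven-membered ring lets the trans-diol reach the gauche O–C–C–O angle a dioxolane needs, and the ketal tolerates the basic, hydridic and silver/palladium conditions ahead.

Step 10
Reactants: 13 methyl (3S,4S)-3,4-(isopropylidenedioxy)-5,5-dimethylbicyclo[4.1.1]octane-1-carboxylate
Product: 14 (3S,4S)-3,4-(isopropylidenedioxy)-5,5-dimethylbicyclo[4.1.1]octane-1-carboxylic acid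
Conditions: LiOH, THF–MeOH–H2O, 40 °C; then 1 M HCl to pH 4, 0 °C
Reagents that add atoms: lithium hydroxide [Li+].[OH-]
Why: Saponification; the tied-back cyclobutane bridgehead keeps the quaternary ester accessible and there is no epimerisable centre.

Step 11
Reactants: 14 (3S,4S)-3,4-(isopropylidenedioxy)-5,5-dimethylbicyclo[4.1.1]octane-1-carboxylic acid
Product: 16 (3S,4S)-3,4-(isopropylidenedioxy)-5,5-dimethyl-N-[2,3,5,6-tetrafluoro-4-(trifluoromethyl)phenyl]bicyclo[4.1.1]octane-1-carboxamide, via acid chloride 15 (not isolated)
Conditions: 1-chloro-N,N,2-trimethylprop-1-en-1-amine, CH2Cl2, 0 °C → rt; then ArNH2, pyridine, DMAP, toluene, 80 °C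
Reagents that add atoms: 1-chloro-N,N,2-trimethylprop-1-en-1-amine (Ghosez reagent, chlorine of 15) CC(C)=C(Cl)N(C)C; 2,3,5,6-tetrafluoro-4-(trifluoromethyl)aniline Nc1c(F)c(F)c(C(F)(F)F)c(F)c1F
Why: Acid chloride formation under neutral conditions spares the acetonide, and acylation of the weakly nucleophilic aniline gives the acidic, weakly coordinating N-aryl amide that leaves room on palladium for an external chiral ligand.

Step 12
Reactants: 16 N-aryl carboxamide acetonide; 17 2-iodopropene
Product: 18 N-aryl carboxamide acetonide bearing a prop-1-en-2-yl group on C5, cis to the amide and anti to the C3–C11 bridge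
Conditions: Pd(OAc)2 (10 mol %), N-[1-(4-benzyl-4,5-dihydro-1,3-oxazol-2-yl)-2,2-dimethylpropyl]acetamide (15 mol %; the like diastereomer, as the antipode that gives 18), Ag2CO3, t-AmylOH, 80 °C, sealed tube
Reagents that add atoms: none
Why: Ligand-accelerated, amide-directed β-C(sp3)–H alkenylation of a 1-substituted cyclobutanecarboxamide through a divalent/tetravalent palladium cycle: cyclopalladation reaches only the cyclobutane hydrogens cis to the amide, on the face away from the bridge, which sets C5 and makes C4 and C10 stereogenic, while the chiral N-acyl aminomethyl-oxazoline ligand chooses between the diastereotopic methylenes in favour of C5 (the one on the side of the C2 oxygen), the s-rich cyclobutane C–H bonds react before C3–H, and any C9 isomer is a separable diastereomer.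

Step 13
Reactants: 18 C5-isopropenyl carboxamide; 19 (bromoethynyl)triisopropylsilane
Product: 20 N-aryl carboxamide acetonide bearing C5-isopropenyl and C9-(triisopropylsilyl)ethynyl groups, both cis to the amide
Conditions: Pd(OAc)2 (10 mol %), 2-picoline (20 mol %), Ag2CO3, 1,2-dichloroethane, 90 °C
Reagents that add atoms: none
Why: Pyridine-ligand-enabled, amide-directed C(sp3)–H alkynylation of a carbocyclic β-methylene with a bulky silyl bromoalkyne; the C9 hydrogen is the only cyclobutane C–H still cis to the amide, so C9 is set on the same face as the amide and the isopropenyl group.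

Step 14
Reactants: 20 C5-isopropenyl C9-silylethynyl carboxamide
Product: 21 N-Boc derivative of 20
Conditions: Boc2O, DMAP, MeCN, 50 °C
Reagents that add atoms: di-tert-butyl dicarbonate CC(C)(C)OC(=O)OC(=O)OC(C)(C)C
Why: N-acylation of the acidic anilide N–H gives a twisted, electronically activated imide, the usual way to make such directing amides cleavable.

Step 15
Reactants: 21 N-Boc imide
Product: 22 primary alcohol (C4–CH2OH) with C5-isopropenyl, C9-silylethynyl and acetonide unchanged
Conditions: LiBH4, THF–MeOH, 0 °C → rt
Reagents that add atoms: none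
Why: Hydride reduction of an N-Boc-activated amide; the electron-poor carbamate anion is a good leaving group, so the small borohydride takes the acyl carbon down to the alcohol and leaves alkene, silylalkyne and ketal alone.

Step 16
Reactants: 22 primary alcohol
Product: 23 methanesulfonate of 22
Conditions: MsCl, Et3N, CH2Cl2, 0 °C
Reagents that add atoms: methanesulfonyl chloride CS(=O)(=O)Cl
Why: Standard mesylation of an unhindered oxygen; no carbon centre is involved.

Step 17
Reactants: 23 methanesulfonate
Product: 24 C4-methyl compound with C5-isopropenyl, C9-silylethynyl and acetonide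
Conditions: LiEt3BH, THF, reflux
Reagents that add atoms: none
Why: SN2 hydride displacement with lithium triethylborohydride, the reagent of choice for neopentyl-type sulfonates; a two-electron path is chosen because a cyclobutylcarbinyl radical or cation would open or enlarge the four-membered ring.

Step 18
Reactants: 24 C4-methyl compound
Product: 25 C5-acetyl compound with the C9-silylethynyl group retained
Conditions: O3, CH2Cl2, −78 °C; Me2S
Reagents that add atoms: ozone [O-][O+]=O
Why: Ozonolysis cleaves the electron-rich 1,1-disubstituted alkene far faster than the hindered silylalkyne, and C5 should hold its configuration because the acetyl group already occupies the less crowded face, away from C3 and C11.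

Step 19
Reactants: 25 C5-acetyl C9-silylethynyl compound
Product: 26 C5-acetyl C9-ethynyl compound
Conditions: Bu4NF, AcOH, THF, 0 °C → rt
Reagents that add atoms: none
Why: Fluoride-induced C-desilylation of the alkyne, buffered with acetic acid so that the methyl ketone is not enolised.

Step 20
Reactants: 26 C5-acetyl C9-ethynyl compound
Product: 27 C5-[1-(tert-butyldimethylsilyloxy)vinyl] C9-ethynyl compound
Conditions: TBSOTf, Et3N, CH2Cl2, −78 → 0 °C
Reagents that add atoms: tert-butyldimethylsilyl triflate CC(C)(C)[Si](C)(C)OS(=O)(=O)C(F)(F)F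
Why: Soft enolisation goes toward the methyl group (C7), because the alternative would remove the shielded C5 hydrogen and place an exocyclic double bond on the strained cyclobutane.

Step 21
Reactants: 27 silyl enol ether alkyne
Product: 29 tricyclic enone acetonide (ketone C6 on C5; C7=C8 with the methyl on C8), via exo-methylene ketone 28 (not isolated)
Conditions: Ph3PAuCl (5 mol %), AgBF4 (5 mol %), CH2Cl2–H2O (10:1), rt → 40 °C; then DBU, CH2Cl2, rt
Reagents that add atoms: none
Why: Conia-ene-type carbocyclisation of a silyl enol ether onto a terminal alkyne catalysed by monovalent gold (6-exo-dig): C7 attacks the activated internal alkyne carbon C8, which the 1,3-cis, pseudo-axial placement of both arms brings within reach; the unlike arms fix the connectivity (ketone on C5, methyl-bearing carbon on C9), conversion of an alkyne pays for the added strain, DBU moves the exocyclic double bond of 28 into conjugation, and no new stereocentre arises.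

Step 22
Reactants: 29 tricyclic enone acetonide
Product: 30 tricyclic enone (1S,2S)-trans-diol
Conditions: AcOH–H2O (4:1), 40 °C
Reagents that add atoms: none
Why: Acid hydrolysis of a ketal; the strained trans-fused dioxolane should open under acid mild enough to leave the cyclobutane-fused enone intact.

Step 23
Reactants: 30 tricyclic enone diol; 31 (S)-2-methylbutanoic acid
Product: 32 C2 (S)-2-methylbutanoate with free C1–OH
Conditions: EDC·HCl, DMAP (cat.), CH2Cl2, 0 °C
Reagents that add atoms: none
Why: Steglich-type esterification selects C2–OH, flanked by a CH2, over the neopentyl C1–OH next to C11; the low temperature protects the α-stereocentre of the acid, and material of the wrong enantiomeric series becomes a separable diastereomer here.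

Step 24
Reactants: 32 C2 mono-ester; 33 angelic acid
Product: 35 target CNP0323606.1, via mixed Yamaguchi anhydride 34 (not isolated)
Conditions: 33, 2,4,6-trichlorobenzoyl chloride, Et3N, toluene, rt; then 32, toluene, 80 °C
Reagents that add atoms: 2,4,6-trichlorobenzoyl chloride (aroyl part of 34 only) O=C(Cl)c1c(Cl)cc(Cl)cc1Cl
Why: Yamaguchi-type acylation with the preformed mixed anhydride and without a nucleophilic catalyst, the established way to put an angelate on a hindered secondary alcohol without Z-to-E isomerisation to the tiglate.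

## Compound list

1 | methyl 3-oxocyclobutane-1-carboxylate | COC(=O)C1CC(=O)C1 | starting material
2 | methyl cis-3-hydroxycyclobutane-1-carboxylate | COC(=O)[C@H]1C[C@@H](O)C1 | intermediate
3 | methyl cis-3-(p-toluenesulfonyloxy)cyclobutane-1-carboxylate | COC(=O)[C@H]1C[C@@H](OS(=O)(=O)c2ccc(C)cc2)C1 | intermediate
4 | methyl bicyclo[1.1.0]butane-1-carboxylate | COC(=O)C12CC1C2 | intermediate
5 | 4-methylpent-1-en-3-one | CC(C)C(=O)C=C | starting material
6 | 3-(tert-butyldimethylsilyloxy)-4-methylpenta-1,3-diene | CC(C)=C(O[Si](C)(C)C(C)(C)C)C=C | intermediate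
7 | methyl 4-(tert-butyldimethylsilyloxy)-5,5-dimethylbicyclo[4.1.1]oct-3-ene-1-carboxylate (not isolated) | COC(=O)C12CC=C(O[Si](C)(C)C(C)(C)C)C(C)(C)C(C1)C2 | intermediate
8 | methyl 5,5-dimethyl-4-oxobicyclo[4.1.1]octane-1-carboxylate (achiral) | COC(=O)C12CCC(=O)C(C)(C)C(C1)C2 | intermediate
9 | methyl 5,5-dimethyl-4-(triethylsilyloxy)bicyclo[4.1.1]oct-3-ene-1-carboxylate | COC(=O)C12CC=C(O[Si](CC)(CC)CC)C(C)(C)C(C1)C2 | intermediate
10 | C1–C2 silyloxy-oxirane of 9, oxygen on the face that becomes (2S) (not isolated) | CC[Si](CC)(CC)O[C@]12O[C@H]1CC3(C(=O)OC)CC(C3)C2(C)C | intermediate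
11 | methyl (3S)-3-hydroxy-5,5-dimethyl-4-oxobicyclo[4.1.1]octane-1-carboxylate | O=C1[C@@H](O)CC2(C(=O)OC)CC(C2)C1(C)C | intermediate
12 | methyl (3S,4S)-3,4-dihydroxy-5,5-dimethylbicyclo[4.1.1]octane-1-carboxylate | O[C@@H]1[C@@H](O)CC2(C(=O)OC)CC(C2)C1(C)C | intermediate
13 | methyl (3S,4S)-3,4-(isopropylidenedioxy)-5,5-dimethylbicyclo[4.1.1]octane-1-carboxylate | O1[C@@H]2[C@@H](OC1(C)C)CC3(C(=O)OC)CC(C3)C2(C)C | intermediate
14 | corresponding carboxylic acid | O1[C@@H]2[C@@H](OC1(C)C)CC3(C(=O)O)CC(C3)C2(C)C | intermediate
15 | corresponding acid chloride (not isolated) | O1[C@@H]2[C@@H](OC1(C)C)CC3(C(=O)Cl)CC(C3)C2(C)C | intermediate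
16 | N-[2,3,5,6-tetrafluoro-4-(trifluoromethyl)phenyl] carboxamide | O1[C@@H]2[C@@H](OC1(C)C)CC3(C(=O)Nc4c(F)c(F)c(C(F)(F)F)c(F)c4F)CC(C3)C2(C)C | intermediate
17 | 2-iodopropene | CC(I)=C | starting material
18 | amide with C5-isopropenyl, cis to the amide and anti to the bridge | O1[C@@H]2[C@@H](OC1(C)C)C[C@@]3(C(=O)Nc4c(F)c(F)c(C(F)(F)F)c(F)c4F)[C@H](C(C)=C)[C@H](C3)C2(C)C | intermediate
19 | (bromoethynyl)triisopropylsilane | BrC#C[Si](C(C)C)(C(C)C)C(C)C | starting material
20 | amide with C5-isopropenyl and C9-(triisopropylsilyl)ethynyl, all cis | O1[C@@H]2[C@@H](OC1(C)C)C[C@@]3(C(=O)Nc4c(F)c(F)c(C(F)(F)F)c(F)c4F)[C@H](C(C)=C)[C@H]([C@@H]3C#C[Si](C(C)C)(C(C)C)C(C)C)C2(C)C | intermediate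
21 | N-Boc imide of 20 | O1[C@@H]2[C@@H](OC1(C)C)C[C@@]3(C(=O)N(C(=O)OC(C)(C)C)c4c(F)c(F)c(C(F)(F)F)c(F)c4F)[C@H](C(C)=C)[C@H]([C@@H]3C#C[Si](C(C)C)(C(C)C)C(C)C)C2(C)C | intermediate
22 | C4-hydroxymethyl compound | O1[C@@H]2[C@@H](OC1(C)C)C[C@@]3(CO)[C@H](C(C)=C)[C@H]([C@@H]3C#C[Si](C(C)C)(C(C)C)C(C)C)C2(C)C | intermediate
23 | C4-(mesyloxymethyl) compound | O1[C@@H]2[C@@H](OC1(C)C)C[C@@]3(COS(C)(=O)=O)[C@H](C(C)=C)[C@H]([C@@H]3C#C[Si](C(C)C)(C(C)C)C(C)C)C2(C)C | intermediate
24 | C4-methyl compound | O1[C@@H]2[C@@H](OC1(C)C)C[C@@]3(C)[C@H](C(C)=C)[C@H]([C@@H]3C#C[Si](C(C)C)(C(C)C)C(C)C)C2(C)C | intermediate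
25 | C5-acetyl, C9-silylethynyl compound | O1[C@@H]2[C@@H](OC1(C)C)C[C@@]3(C)[C@H](C(C)=O)[C@H]([C@@H]3C#C[Si](C(C)C)(C(C)C)C(C)C)C2(C)C | intermediate
26 | C5-acetyl, C9-ethynyl compound | O1[C@@H]2[C@@H](OC1(C)C)C[C@@]3(C)[C@H](C(C)=O)[C@H]([C@@H]3C#C)C2(C)C | intermediate
27 | C5-[1-(TBS-oxy)vinyl], C9-ethynyl compound | O1[C@@H]2[C@@H](OC1(C)C)C[C@@]3(C)[C@H](C(=C)O[Si](C)(C)C(C)(C)C)[C@H]([C@@H]3C#C)C2(C)C | intermediate
28 | tricyclic C6 ketone with exocyclic methylene on C8 (not isolated) | O1[C@@H]2[C@@H](OC1(C)C)C[C@@]3(C)[C@@H]4C(=O)CC(=C)[C@H]3[C@@H]4C2(C)C | intermediate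
29 | tricyclic enone acetonide | O1[C@@H]2[C@@H](OC1(C)C)C[C@@]3(C)[C@@H]4C(=O)C=C(C)[C@H]3[C@@H]4C2(C)C | intermediate
30 | tricyclic enone (1S,2S)-diol | O[C@@H]1[C@@H](O)C[C@@]2(C)[C@@H]3C(=O)C=C(C)[C@H]2[C@@H]3C1(C)C | intermediate
31 | (S)-2-methylbutanoic acid | CC[C@H](C)C(=O)O | starting material
32 | C2 (S)-2-methylbutanoate, C1–OH free | O[C@@H]1[C@@H](OC(=O)[C@@H](C)CC)C[C@@]2(C)[C@@H]3C(=O)C=C(C)[C@H]2[C@@H]3C1(C)C | intermediate
33 | angelic acid | C/C=C(/C)C(=O)O | starting material
34 | angelic 2,4,6-trichlorobenzoic anhydride (not isolated) | C/C=C(/C)C(=O)OC(=O)c1c(Cl)cc(Cl)cc1Cl | intermediate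
35 | CNP0323606.1, local (1S,2S,4R,5R,9R,10S), (S)-2-methylbutanoate, (Z)-angelate | C/C=C(/C)C(=O)O[C@@H]1[C@@H](OC(=O)[C@@H](C)CC)C[C@@]2(C)[C@@H]3C(=O)C=C(C)[C@H]2[C@@H]3C1(C)C | target

## Step count and risks

Total step count: 24. Longest linear sequence: 23 (steps 1–3 and 5–24; step 4 is the side branch).

**Step 5.**
- What may go wrong: a plain methyl ester binds the Lewis acid only weakly. Acid-induced isomerisation or oligomerisation of 4, or hydrolysis of 6, may then outrun attack by the fully substituted terminus C11, or the sequence may stall after the first bond.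
- Fallback (from 4, back at 8): the acceptor is changed to a chelating one instead of forcing the conditions.
- Saponification of 4 (LiOH, THF–H2O, 0 °C) would give bicyclo[1.1.0]butane-1-carboxylic acid F1.
- EDC coupling with 3,5-dimethylpyrazole would give (bicyclo[1.1.0]butan-1-yl)(3,5-dimethyl-1H-pyrazol-1-yl)methanone F2. Its carbonyl oxygen and pyrazole nitrogen bind Sc(OTf)3 at two points, the activation mode best documented for bicyclobutane annulations.
- Reaction with 6 (Sc(OTf)3 10 mol %, CH2Cl2, 0 °C) should give the N-acylpyrazole silyl enol ether cycloadduct F3.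
- K2CO3 in MeOH would exchange the pyrazolide for methoxide and cleave the enol ether in the same flask, which returns the material to 8.

**Step 12.**
- What may go wrong: discrimination between the two diastereotopic cyclobutane methylenes may be insufficient, alkenylation may occur at both, or oxidative addition of the 1,1-disubstituted alkenyl iodide to the crowded palladacycle may be slow.
- Fallback (from 16, back at 18): the alkenyl iodide/tetravalent palladium manifold is replaced by a C–H/organoboron cross-coupling that cycles between divalent and zerovalent palladium.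
- Conditions: Pd(OAc)2, a Boc-protected α-amino O-methylhydroxamic acid ligand (the ligand class developed for 1-substituted cyclobutanecarboxamides), isopropenylboronic acid pinacol ester, Ag2CO3, Na2CO3, 1,4-benzoquinone, H2O, t-AmylOH, 70 °C.
- Transmetalation takes the place of the hindered oxidative addition, and a different chiral pocket makes the C5/C9 choice. No compound outside the list is made (F0).

**Step 21.**
- What may go wrong: the closure has to build a strained bicyclo[3.1.1]heptanone on an already strained cage. If attack on the gold-bound alkyne is slow, protodesilylation of the enol ether and hydration of the alkyne take over and erase the difference between the two arms.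
- Fallback (from 27, back at 29): the nucleophilic site is locked as a halide and the ring is closed by a site-specific Reformatsky-type aldol.
- NBS (THF, −78 °C) would convert 27 into the C5-bromoacetyl C9-ethynyl compound F4.
- Hydration of the alkyne (Ph3PAuNTf2 cat., dioxane–H2O, 50 °C) would give the C5-bromoacetyl C9-acetyl compound F5.
- SmI2 (THF, −78 °C) would generate the samarium enolate only at C7, which adds to the C8 ketone to give the tricyclic β-hydroxy ketone F6 (configuration at C8 immaterial).
- Burgess reagent (toluene, 50 °C), followed by DBU if some exocyclic isomer 28 forms, would deliver 29 without passing through base-induced retro-aldol scrambling.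

## Further compounds

F1 | step 5 | bicyclo[1.1.0]butane-1-carboxylic acid | OC(=O)C12CC1C2
F2 | step 5 | (bicyclo[1.1.0]butan-1-yl)(3,5-dimethyl-1H-pyrazol-1-yl)methanone | Cc1cc(C)n(n1)C(=O)C12CC1C2
F3 | step 5 | N-acylpyrazole silyl enol ether cycloadduct | Cc1cc(C)n(n1)C(=O)C12CC=C(O[Si](C)(C)C(C)(C)C)C(C)(C)C(C1)C2
F0 | step 12 | none | none
F4 | step 21 | C5-bromoacetyl C9-ethynyl compound | O1[C@@H]2[C@@H](OC1(C)C)C[C@@]3(C)[C@H](C(=O)CBr)[C@H]([C@@H]3C#C)C2(C)C
F5 | step 21 | C5-bromoacetyl C9-acetyl compound | O1[C@@H]2[C@@H](OC1(C)C)C[C@@]3(C)[C@H](C(=O)CBr)[C@H]([C@@H]3C(C)=O)C2(C)C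
F6 | step 21 | tricyclic β-hydroxy ketone (C8 carbinol) | O1[C@@H]2[C@@H](OC1(C)C)C[C@@]3(C)[C@@H]4C(=O)CC(C)(O)[C@H]3[C@@H]4C2(C)C
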